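- A single run at a single charge cannot show how ring answers to dilution, yet I had to forecast a new charge from the elm run.

| flask | starting material | remark | time |
|---|---|---|---|
| elm | 0.36 M | run made earlier |  |
| flask | 0.18 M |  | 6.0 h |

elm run (percent of the starting material charged)

| time / min | ring / % |
|---|---|
| 8.00 | 25 |
| 15.0 | 34 |
| 25.0 | 44 |
| 40.0 | 54 |
| 60.0 | 51 |
| 120 | 42 |

(each reading ± 2 percentage points)

- when, up to 6.0 h, the flask holds most ring
- the amount of ring, in percent of the starting material charged, at that time
- the first time at which ring reaches 29%, in the same percent



- I began with the mean rate to the first reading, g, the share of the charge turned to ring per minute: 0.0312 min⁻¹.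
- Held steady, g reached 29% in 9.28 min.
- The curve bent, though. Between the first two readings the mean rate g2 was 0.0129 min⁻¹, slower than g, so that time was too short.
- Stepping on from the first reading at g2, the elm run reached the level at 11.1 min, a correction of 1.82 min.
- This gave my carried quantity, the mean filling rate m, the share of the charge turned to ring per minute from the start to the level: 0.0261 min⁻¹.
- The weak link was moving m to the flask, at half the elm charge. A step whose rate followed the square of the charge would have stretched the time to 22.2 min.
- I reforged that link by assuming that ring closes within one molecule. A first-order step keeps m unchanged, so I committed to 0.185 h for the flask.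
- The forecast gave 1.4 h, 45% and 0.38 h, holding that “Halving the concentration halves the formation rate”, so its time to the level was longer than mine.
- The flask held most ring, 57.7%, at 1.05 h, and reached the level at 0.177 h, so its m was 0.0273 min⁻¹.

    starting material + open dimer → open trimer (k = 4.29 × 10⁻⁴ M⁻¹ s⁻¹)
    starting material ⇌ ring (K = 2.98, k = 6.19 × 10⁻⁴ s⁻¹)
    2 starting material → open dimer (k = 4.23 × 10⁻⁴ M⁻¹ s⁻¹)
    ring ⇌ isomer of the product (K = 0.599, k = 4.30 × 10⁻⁵ s⁻¹)

- At the start of the flask, the forward ring step used starting material 4.1 times as fast as the step to open dimer. The same ratio, with the way back from ring not counted, stood at 30 at 6.00 h, when open dimer held 15.9% of the starting material charged.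

Readings and results stem from a simulated flask for an exercise, and the scatter is random.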